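Ring atoms are labelled C1 (CO2Me), C2 (side chain), C3, C4, C5 (CH3), C6 (one-carbon bridge), C7 (tertiary OH), C8, C9 and C10 (secondary OH). The route rests on disconnecting C6–C7 together with C8–C9: a type 2 intramolecular Diels–Alder reaction closes the six-membered ring C5–C6–C7–C8–C9–C10 and, through the same C6–C7 bond, the seven-membered ring C1–C7 in one operation. It exploits the one-atom bridge C6 between the bridgeheads C5 and C7 and the 1,4-related oxygens at C7 and C10. The precursor is an acyclic triene: a 2-silyloxy-1,3-diene (C9=C10–C5=C6) tethered through C4–C1 to a 2-substituted acrolein (C8=C7–CHO), whose formyl group is a masked hydroxyl.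

Key step: step 8

Remark: bicyclic compounds are named with von Baeyer locants (1 = C7, 2 = C1, 3 = C2, 4 = C3, 5 = C4, 6 = C5, 7 = C10, 8 = C9, 9 = C8, 10 = C6); the Why lines use the labels C1–C10.
Assumption: in step 2 the enantiomer of the phosphoramidite ligand is the one that gives (R)-5 (its antipode would give ent-5); compounds 1, 2, 4, 6, 8, 11, 26 and 27 are purchased.

Step 1
Reactants: 1 4-(benzyloxy)but-1-ene; 2 allyl methyl carbonate
Product: 3 (E)-5-(benzyloxy)pent-2-en-1-yl methyl carbonate
Conditions: second-generation Grubbs catalyst (3 mol%), 2 (3 equiv), CH2Cl2, 40 °C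
Reagents that add atoms: none
Why: Olefin cross-metathesis of two terminal alkenes is driven by loss of ethene and should give the (E)-allylic carbonate as the main isomer.

Step 2
Reactants: 3 (E)-5-(benzyloxy)pent-2-en-1-yl methyl carbonate; 4 dimethyl malonate
Product: 5 dimethyl 2-[(3R)-5-(benzyloxy)pent-1-en-3-yl]malonate
Conditions: [Ir(cod)Cl]2 (2 mol%), O,O'-(1,1'-binaphthalene-2,2'-diyl) N,N-bis(1-phenylethyl)phosphoramidite (single enantiomer, 4 mol%), TBD (8 mol%), THF, rt
Reagents that add atoms: none
Why: Iridium-catalysed asymmetric allylic alkylation should give the branched malonate, the chiral phosphoramidite on the allyl–iridium intermediate deciding the face of attack and thereby setting C2.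

Step 3
Reactants: 5 dimethyl 2-[(3R)-5-(benzyloxy)pent-1-en-3-yl]malonate; 6 1-bromo-3-methylbut-2-ene
Product: 7 dimethyl 2-[(3R)-5-(benzyloxy)pent-1-en-3-yl]-2-(3-methylbut-2-en-1-yl)malonate
Conditions: NaH, THF/DMF, 0 °C to rt
Reagents that add atoms: none
Why: Malonate alkylation (SN2) with the reactive allylic bromide makes C1 quaternary, so that C1 is not stereogenic and carries no acidic hydrogen up to the cycloaddition.

Step 4
Reactants: 8 but-3-en-2-one
Product: 10 3-bromobut-3-en-2-one, via 3,4-dibromobutan-2-one 9 (not isolated)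
Conditions: Br2, CH2Cl2, 0 °C; then Et3N, 0 °C
Reagents that add atoms: bromine, BrBr
Why: Bromine addition to the enone followed by E1cB loss of HBr from the dibromo ketone (bromination–dehydrobromination) gives the α-bromo enone.

Step 5
Reactants: 7 dimethyl 2-[(3R)-5-(benzyloxy)pent-1-en-3-yl]-2-(3-methylbut-2-en-1-yl)malonate; 11 9-borabicyclo[3.3.1]nonane (9-BBN); 10 3-bromobut-3-en-2-one
Product: 13 dimethyl 2-[(3S)-1-(benzyloxy)-6-methylidene-7-oxooctan-3-yl]-2-(3-methylbut-2-en-1-yl)malonate, via alkylborane 12 (not isolated)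
Conditions: 11, THF, 0 °C to rt; then 10, Pd(dppf)Cl2 (5 mol%), AsPh3 (10 mol%), Cs2CO3, DMF/H2O, rt
Reagents that add atoms: none
Why: 9-BBN should hydroborate the monosubstituted vinyl group far faster than the trisubstituted prenyl alkene, and the primary alkylborane couples with the α-bromo enone in a B-alkyl Suzuki–Miyaura cross-coupling.

Step 6
Reactants: 13 dimethyl 2-[(3S)-1-(benzyloxy)-6-methylidene-7-oxooctan-3-yl]-2-(3-methylbut-2-en-1-yl)malonate
Product: 15 dimethyl 2-[(3S)-1-(benzyloxy)-6-methylidene-7-oxooctan-3-yl]-2-(2-oxoethyl)malonate, via ozonide 14 (not isolated)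
Conditions: O3, CH2Cl2, −78 °C (Sudan Red 7B as end-point indicator); then PPh3, −78 °C to rt
Reagents that add atoms: ozone, O=[O+][O-]
Why: Ozonolysis with reductive work-up; electrophilic ozone should consume the electron-rich trisubstituted prenyl alkene well before the electron-poor 1,1-disubstituted enone, the indicator marking the end point.

Step 7
Reactants: 15 dimethyl 2-[(3S)-1-(benzyloxy)-6-methylidene-7-oxooctan-3-yl]-2-(2-oxoethyl)malonate
Product: 16 dimethyl 2-[(3S)-1-(benzyloxy)-6-methylidene-7-oxooctan-3-yl]-2-(3-oxoprop-1-en-2-yl)malonate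
Conditions: aq. CH2O (37%), pyrrolidine (10 mol%), EtCO2H (10 mol%), i-PrOH, 45 °C
Reagents that add atoms: formaldehyde, C=O
Why: Amine-catalysed α-methylenation (Mannich condensation with formaldehyde, then elimination) of the only enamine-forming aldehyde gives the 2-substituted acrolein.

Step 8
Reactants: 16 dimethyl 2-[(3S)-1-(benzyloxy)-6-methylidene-7-oxooctan-3-yl]-2-(3-oxoprop-1-en-2-yl)malonate
Product: 18 dimethyl 3-[2-(benzyloxy)ethyl]-7-[(tert-butyldimethylsilyl)oxy]-1-formylbicyclo[4.3.1]dec-6-ene-2,2-dicarboxylate (C-1 and C-3 configured as C7 and C2 of the target), via silyloxydiene 17 (not isolated)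
Conditions: TBSOTf (1.2 equiv), Et3N (2.5 equiv), CH2Cl2, −78 to 0 °C; NaHCO3 wash, solvent exchange; toluene (0.01 M), BHT, 80–110 °C
Reagents that add atoms: tert-butyldimethylsilyl trifluoromethanesulfonate, CC(C)(C)[Si](C)(C)OS(=O)(=O)C(F)(F)F
Why: Soft enolisation of the methyl ketone, the only enolisable site, gives the 2-silyloxy-1,3-diene 17, which on heating should add to the tethered 2-substituted acrolein in a concerted but asynchronous [4+2] cycloaddition; the closest known reaction type is the type 2 intramolecular Diels–Alder reaction (diene tethered at an internal carbon), also viewed as an intramolecular double Michael addition. The six-membered ring C5–C6–C7–C8–C9–C10 is closed by the cycloaddition itself (bonds C6–C7 and C8–C9) and the seven-membered ring C1–C2–C3–C4–C5–C6–C7 is closed in the same event by the C6–C7 bond as the bridging ring, in the 1,3-bridged (meta) mode. The new stereocentre C7 is controlled by C2, whose CH2CH2OBn group takes the outward pseudo-equatorial position in the chair-like forming seven-membered ring, while C1 is kept non-stereogenic by the geminal diester. Regioselectivity is secured by the four-atom tether, which excludes the 1,4-bridged mode, and by the matching polarisation (nucleophilic C9 to electrophilic C8, siloxy carbon C10 para to formyl-bearing C7). Chemoselectivity for the enal C=C over its C=O and over hetero-Diels–Alder paths needs a Lewis-acid-free thermal stage, which excess Et3N and the bicarbonate wash should secure. The product keeps the C5=C10 bridgehead silyl enol ether for the regiospecific methylation of step 9 and the formyl group as the masked C7 hydroxyl.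

Step 9
Reactants: 18 dimethyl 3-[2-(benzyloxy)ethyl]-7-[(tert-butyldimethylsilyl)oxy]-1-formylbicyclo[4.3.1]dec-6-ene-2,2-dicarboxylate
Product: 19 dimethyl 3-[2-(benzyloxy)ethyl]-1-formyl-6-methyl-7-oxobicyclo[4.3.1]decane-2,2-dicarboxylate
Conditions: MeI (5 equiv), tetrabutylammonium difluorotriphenylsilicate (TBAT, 1.2 equiv), THF, −20 °C to rt
Reagents that add atoms: iodomethane, CI
Why: Fluoride-induced cleavage of the silyl enol ether gives the bridgehead ammonium enolate regiospecifically and this is C-methylated at C5 (enolate alkylation), the configuration of the quaternary C5 being dictated by the bicyclic frame, which offers only the exo face.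

Step 10
Reactants: 19 dimethyl 3-[2-(benzyloxy)ethyl]-1-formyl-6-methyl-7-oxobicyclo[4.3.1]decane-2,2-dicarboxylate
Product: 21 methyl (1S,2S,3S,6R)-3-[2-(benzyloxy)ethyl]-1-formyl-6-methyl-7-oxobicyclo[4.3.1]decane-2-carboxylate, via C-2 epimer mixture 20 (not isolated)
Conditions: LiCl, H2O, DMSO, 140 °C; then DBU (0.2 equiv), toluene, rt
Reagents that add atoms: none
Why: Krapcho dealkoxycarbonylation removes one geminal ester and the DBU treatment equilibrates C1 by enolisation to the more stable epimer (ester equatorial, trans to the C2 substituent), so that both C1 epimers converge.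

Step 11
Reactants: 21 methyl (1S,2S,3S,6R)-3-[2-(benzyloxy)ethyl]-1-formyl-6-methyl-7-oxobicyclo[4.3.1]decane-2-carboxylate
Product: 23 methyl 3-[2-(benzyloxy)ethyl]-1-hydroxy-6-methyl-7-oxobicyclo[4.3.1]decane-2-carboxylate (configuration as in 31), via formate 22 (not isolated)
Conditions: mCPBA, NaHCO3, CH2Cl2, 0 °C to rt; then KHCO3 (cat.), MeOH, rt
Reagents that add atoms: 3-chloroperbenzoic acid, OOC(=O)c1cccc(Cl)c1
Why: Baeyer–Villiger oxidation of the aldehyde on the fully substituted bridgehead should proceed with migration of the tertiary carbon and retention at C7, the aldehyde reacting faster than the hindered C10 ketone, and the formate is then cleaved by mild methanolysis.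

Step 12
Reactants: 23 methyl 3-[2-(benzyloxy)ethyl]-1-hydroxy-6-methyl-7-oxobicyclo[4.3.1]decane-2-carboxylate
Product: 24 methyl 1-hydroxy-3-(2-hydroxyethyl)-6-methyl-7-oxobicyclo[4.3.1]decane-2-carboxylate (configuration as in 31)
Conditions: H2 (1 atm), Pd/C, EtOAc, rt
Reagents that add atoms: none
Why: Hydrogenolysis of the benzyl ether over Pd/C; no alkene or other reducible group competes under these conditions.

Step 13
Reactants: 24 methyl 1-hydroxy-3-(2-hydroxyethyl)-6-methyl-7-oxobicyclo[4.3.1]decane-2-carboxylate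
Product: 25 methyl 1-hydroxy-6-methyl-7-oxo-3-(2-oxoethyl)bicyclo[4.3.1]decane-2-carboxylate (configuration as in 31)
Conditions: Dess–Martin periodinane, NaHCO3, CH2Cl2, 0 °C to rt
Reagents that add atoms: none
Why: Dess–Martin oxidation converts the only primary alcohol into the aldehyde, the tertiary C7 alcohol being inert.

Step 14
Reactants: 26 2-methylbut-3-en-2-ol; 27 (E)-but-2-enal
Product: 28 (E)-4-hydroxy-4-methylpent-2-enal
Conditions: second-generation Hoveyda–Grubbs catalyst (2 mol%), 27 (5 equiv), CH2Cl2, 40 °C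
Reagents that add atoms: none
Why: Olefin cross-metathesis with crotonaldehyde as acrolein equivalent (propene is lost) should give the (E)-enal.

Step 15
Reactants: 25 methyl 1-hydroxy-6-methyl-7-oxo-3-(2-oxoethyl)bicyclo[4.3.1]decane-2-carboxylate; 28 (E)-4-hydroxy-4-methylpent-2-enal
Product: 29 methyl 1-hydroxy-3-[(2E,4E)-6-hydroxy-6-methyl-1-oxohepta-2,4-dien-2-yl]-6-methyl-7-oxobicyclo[4.3.1]decane-2-carboxylate (configuration as in 31)
Conditions: pyrrolidine (20 mol%), 4-(dimethylamino)benzoic acid (20 mol%), 28 (3 equiv), CH2Cl2, rt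
Reagents that add atoms: none
Why: Amine-catalysed cross-aldol condensation (enamine addition, then elimination) of the enolisable aldehyde 25 with the non-enolisable enal 28 should give the 2-substituted dienal with the formyl group trans to the β-substituent, which places the dienyl chain cis to C2 as in the target; conjugate addition to 28 is retarded by its fully substituted γ-carbon.

Step 16
Reactants: 29 methyl 1-hydroxy-3-[(2E,4E)-6-hydroxy-6-methyl-1-oxohepta-2,4-dien-2-yl]-6-methyl-7-oxobicyclo[4.3.1]decane-2-carboxylate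
Product: 30 methyl 3-[(2E,4E)-1,6-dihydroxy-6-methylhepta-2,4-dien-2-yl]-1,7-dihydroxy-6-methylbicyclo[4.3.1]decane-2-carboxylate (configuration as in 31)
Conditions: NaBH4, CeCl3·7H2O, MeOH, −40 to 0 °C; immediate neutral work-up
Reagents that add atoms: none
Why: Luche reduction gives 1,2-reduction of the dienal and reduction of the C10 ketone, hydride attacking C10 axially from the face opposite to the C1–C4 bridge so that the equatorial alcohol (trans to the C5 methyl) results.

Step 17
Reactants: 30 methyl 3-[(2E,4E)-1,6-dihydroxy-6-methylhepta-2,4-dien-2-yl]-1,7-dihydroxy-6-methylbicyclo[4.3.1]decane-2-carboxylate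
Product: 31 methyl (1S,2S,3R,6R,7S)-3-[(2E,4E)-1-acetoxy-6-hydroxy-6-methylhepta-2,4-dien-2-yl]-1,7-dihydroxy-6-methylbicyclo[4.3.1]decane-2-carboxylate (CNP0302883.3)
Conditions: AcCl (1.1 equiv), 2,4,6-collidine, CH2Cl2, −78 °C
Reagents that add atoms: acetyl chloride, CC(Cl)=O
Why: Selective acylation of the unhindered primary allylic alcohol at low temperature; the secondary C10 alcohol next to the quaternary C5 and the two tertiary alcohols react far more slowly.

Compound list
1 | 4-(benzyloxy)but-1-ene | C=CCCOCc1ccccc1 | starting material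
2 | allyl methyl carbonate | C=CCOC(=O)OC | starting material
3 | (E)-5-(benzyloxy)pent-2-en-1-yl methyl carbonate | COC(=O)OC/C=C/CCOCc1ccccc1 | intermediate
4 | dimethyl malonate | COC(=O)CC(=O)OC | starting material
5 | dimethyl 2-[(3R)-5-(benzyloxy)pent-1-en-3-yl]malonate | COC(=O)C(C(=O)OC)[C@H](CCOCc1ccccc1)C=C | intermediate
6 | 1-bromo-3-methylbut-2-ene (prenyl bromide) | CC(C)=CCBr | starting material
7 | dimethyl 2-[(3R)-5-(benzyloxy)pent-1-en-3-yl]-2-(3-methylbut-2-en-1-yl)malonate | COC(=O)C(CC=C(C)C)(C(=O)OC)[C@H](CCOCc1ccccc1)C=C | intermediate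
8 | but-3-en-2-one | CC(=O)C=C | starting material
9 | 3,4-dibromobutan-2-one | CC(=O)C(Br)CBr | intermediate
10 | 3-bromobut-3-en-2-one | CC(=O)C(Br)=C | intermediate
11 | 9-borabicyclo[3.3.1]nonane (9-BBN) | B1C2CCCC1CCC2 | starting material
12 | B-alkyl-9-BBN adduct of 7 (boron on the terminal carbon of the former vinyl group) | COC(=O)C(CC=C(C)C)(C(=O)OC)[C@H](CCOCc1ccccc1)CCB1C2CCCC1CCC2 | intermediate
13 | dimethyl 2-[(3S)-1-(benzyloxy)-6-methylidene-7-oxooctan-3-yl]-2-(3-methylbut-2-en-1-yl)malonate | COC(=O)C(CC=C(C)C)(C(=O)OC)[C@H](CCOCc1ccccc1)CCC(=C)C(C)=O | intermediate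
14 | 1,2,4-trioxolane (ozonide) of 13 at the prenyl alkene | COC(=O)C(CC1OOC(C)(C)O1)(C(=O)OC)[C@H](CCOCc1ccccc1)CCC(=C)C(C)=O | intermediate
15 | dimethyl 2-[(3S)-1-(benzyloxy)-6-methylidene-7-oxooctan-3-yl]-2-(2-oxoethyl)malonate | COC(=O)C(CC=O)(C(=O)OC)[C@H](CCOCc1ccccc1)CCC(=C)C(C)=O | intermediate
16 | dimethyl 2-[(3S)-1-(benzyloxy)-6-methylidene-7-oxooctan-3-yl]-2-(3-oxoprop-1-en-2-yl)malonate | COC(=O)C(C(=C)C=O)(C(=O)OC)[C@H](CCOCc1ccccc1)CCC(=C)C(C)=O | intermediate
17 | dimethyl 2-[(3S)-1-(benzyloxy)-7-[(tert-butyldimethylsilyl)oxy]-6-methylideneoct-7-en-3-yl]-2-(3-oxoprop-1-en-2-yl)malonate | COC(=O)C(C(=C)C=O)(C(=O)OC)[C@H](CCOCc1ccccc1)CCC(=C)C(=C)O[Si](C)(C)C(C)(C)C | intermediate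
18 | dimethyl 3-[2-(benzyloxy)ethyl]-7-[(tert-butyldimethylsilyl)oxy]-1-formylbicyclo[4.3.1]dec-6-ene-2,2-dicarboxylate (C-1 and C-3 configured as in 31) | COC(=O)C1(C(=O)OC)[C@H](CCOCc2ccccc2)CCC=3C[C@@]1(C=O)CCC3O[Si](C)(C)C(C)(C)C | intermediate
19 | dimethyl 3-[2-(benzyloxy)ethyl]-1-formyl-6-methyl-7-oxobicyclo[4.3.1]decane-2,2-dicarboxylate (C-1, C-3, C-6 configured as in 31) | COC(=O)C1(C(=O)OC)[C@H](CCOCc2ccccc2)CC[C@]3(C)C[C@@]1(C=O)CCC3=O | intermediate
20 | methyl 3-[2-(benzyloxy)ethyl]-1-formyl-6-methyl-7-oxobicyclo[4.3.1]decane-2-carboxylate, both C-2 epimers | COC(=O)C1[C@H](CCOCc2ccccc2)CC[C@]3(C)C[C@@]1(C=O)CCC3=O | intermediate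
21 | methyl (1S,2S,3S,6R)-3-[2-(benzyloxy)ethyl]-1-formyl-6-methyl-7-oxobicyclo[4.3.1]decane-2-carboxylate | COC(=O)[C@H]1[C@H](CCOCc2ccccc2)CC[C@]3(C)C[C@@]1(C=O)CCC3=O | intermediate
22 | methyl 3-[2-(benzyloxy)ethyl]-1-(formyloxy)-6-methyl-7-oxobicyclo[4.3.1]decane-2-carboxylate (configuration as in 31) | COC(=O)[C@H]1[C@H](CCOCc2ccccc2)CC[C@]3(C)C[C@@]1(OC=O)CCC3=O | intermediate
23 | methyl 3-[2-(benzyloxy)ethyl]-1-hydroxy-6-methyl-7-oxobicyclo[4.3.1]decane-2-carboxylate (configuration as in 31) | COC(=O)[C@H]1[C@H](CCOCc2ccccc2)CC[C@]3(C)C[C@@]1(O)CCC3=O | intermediate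
24 | methyl 1-hydroxy-3-(2-hydroxyethyl)-6-methyl-7-oxobicyclo[4.3.1]decane-2-carboxylate (configuration as in 31) | COC(=O)[C@H]1[C@H](CCO)CC[C@]2(C)C[C@@]1(O)CCC2=O | intermediate
25 | methyl 1-hydroxy-6-methyl-7-oxo-3-(2-oxoethyl)bicyclo[4.3.1]decane-2-carboxylate (configuration as in 31) | COC(=O)[C@H]1[C@H](CC=O)CC[C@]2(C)C[C@@]1(O)CCC2=O | intermediate
26 | 2-methylbut-3-en-2-ol | CC(C)(O)C=C | starting material
27 | (E)-but-2-enal (crotonaldehyde) | C/C=C/C=O | starting material
28 | (E)-4-hydroxy-4-methylpent-2-enal | CC(C)(O)/C=C/C=O | intermediate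
29 | methyl 1-hydroxy-3-[(2E,4E)-6-hydroxy-6-methyl-1-oxohepta-2,4-dien-2-yl]-6-methyl-7-oxobicyclo[4.3.1]decane-2-carboxylate (configuration as in 31) | COC(=O)[C@H]1[C@H](/C(=C\C=C\C(C)(C)O)C=O)CC[C@]2(C)C[C@@]1(O)CCC2=O | intermediate
30 | methyl 3-[(2E,4E)-1,6-dihydroxy-6-methylhepta-2,4-dien-2-yl]-1,7-dihydroxy-6-methylbicyclo[4.3.1]decane-2-carboxylate (configuration as in 31) | COC(=O)[C@H]1[C@H](/C(=C\C=C\C(C)(C)O)CO)CC[C@]2(C)C[C@@]1(O)CC[C@@H]2O | intermediate
31 | methyl (1S,2S,3R,6R,7S)-3-[(2E,4E)-1-acetoxy-6-hydroxy-6-methylhepta-2,4-dien-2-yl]-1,7-dihydroxy-6-methylbicyclo[4.3.1]decane-2-carboxylate | COC(=O)[C@H]1[C@H](/C(=C\C=C\C(C)(C)O)COC(C)=O)CC[C@]2(C)C[C@@]1(O)CC[C@@H]2O | target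

Total step count: 17. Longest linear sequence: 15 steps (steps 1–3, 5–13 and 15–17); steps 4 and 14 prepare the two coupling partners 10 and 28.

Steps most likely to fail

Step 8 (cycloaddition). The C2 substituent may not fully control the face of the dienophile, giving the bridgehead pair C5/C7 in the wrong sense relative to C2. The acrolein unit may also react through its C=O or oligomerise before the strained bridgehead alkene forms. The fallback sets out from 16 and replaces the thermal cycloaddition by an anionic intramolecular double Michael addition under thermodynamic control. LiN(SiMe3)2 in THF at −78 °C should give the lithium cross-conjugated dienolate F1. On warming to 0 °C this should add to the enal and back onto the enone carbon C6 to give the bridgehead lithium enolate F2. The closing Michael addition is reversible, so the diastereomer with the C2 substituent equatorial should accumulate. Addition of MeI and DMPU then methylates C5, and the fallback comes back to the route at 19.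

Step 11 (oxidative removal of the formyl carbon). Hydride may migrate instead of the bridgehead carbon, giving the carboxylic acid, or the C10 ketone may be oxidised to a lactone. The fallback sets out from 21 and accepts the acid. Pinnick oxidation (NaClO2, NaH2PO4, 2-methylbut-2-ene, t-BuOH/H2O) should give the bridgehead carboxylic acid F3. Oxalyl chloride and then the sodium salt of N-hydroxypyridine-2-thione should convert it into the Barton ester F4. Photolysis of F4 under O2 with t-BuSH should give the bridgehead hydroperoxide F5, whose configuration the bicyclic frame fixes. Reduction with P(OMe)3 gives the tertiary alcohol, and the fallback comes back to the route at 23.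

Step 15 (aldol condensation). The enamine of 25 may add in conjugate fashion to 28, 25 may condense with itself, the β-hydroxy ester may open by retro-aldol reaction under amine catalysis, or the alkene geometry may erode. The fallback sets out from 25 and builds the trisubstituted alkene by a sigmatropic shift instead.
- α-Methylenation (aq. CH2O, pyrrolidine, EtCO2H, i-PrOH) should give the 2-substituted acrolein F6.
- Commercial 2-methylbut-3-yn-2-ol is hydrostannylated (Bu3SnH, PdCl2(PPh3)2) to the (E)-vinylstannane F7 and treated with I2 to give (E)-4-iodo-2-methylbut-3-en-2-ol F8.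
- Nozaki–Hiyama–Kishi coupling of F6 with F8 (CrCl2, NiCl2 cat., DMF) should give the divinyl carbinol F9 as a mixture of carbinol epimers.
- 1,3-Transposition of the allylic hydroxyl (Ph3SiOReO3 cat., Et2O, 0 °C) goes through a chair-like [3,3] shift of the perrhenate ester, which should place the dienyl chain cis to C2, and gives the primary dienol F10 that still carries the C10 ketone.
- Reduction of F10 under the conditions of step 16 brings the fallback back to the route at 30.

Further compounds
F1 | step 8 | lithium cross-conjugated dienolate of 16 | COC(=O)C(C(=C)C=O)(C(=O)OC)[C@H](CCOCc1ccccc1)CCC(=C)C(=C)O[Li]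
F2 | step 8 | bridgehead lithium enolate (lithium analogue of 18) | COC(=O)C1(C(=O)OC)[C@H](CCOCc2ccccc2)CCC=3C[C@@]1(C=O)CCC3O[Li]
F3 | step 11 | (1S,2S,3S,6R)-3-[2-(benzyloxy)ethyl]-2-(methoxycarbonyl)-6-methyl-7-oxobicyclo[4.3.1]decane-1-carboxylic acid | COC(=O)[C@H]1[C@H](CCOCc2ccccc2)CC[C@]3(C)C[C@@]1(C(=O)O)CCC3=O
F4 | step 11 | 2-thioxopyridin-1(2H)-yl ester of F3 (Barton ester) | COC(=O)[C@H]1[C@H](CCOCc2ccccc2)CC[C@]3(C)C[C@@]1(C(=O)ON2C=CC=CC2=S)CCC3=O
F5 | step 11 | methyl 3-[2-(benzyloxy)ethyl]-1-hydroperoxy-6-methyl-7-oxobicyclo[4.3.1]decane-2-carboxylate | COC(=O)[C@H]1[C@H](CCOCc2ccccc2)CC[C@]3(C)C[C@@]1(OO)CCC3=O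
F6 | step 15 | methyl 1-hydroxy-6-methyl-7-oxo-3-(3-oxoprop-1-en-2-yl)bicyclo[4.3.1]decane-2-carboxylate | COC(=O)[C@H]1[C@H](C(=C)C=O)CC[C@]2(C)C[C@@]1(O)CCC2=O
F7 | step 15 | (E)-2-methyl-4-(tributylstannyl)but-3-en-2-ol | CC(C)(O)/C=C/[Sn](CCCC)(CCCC)CCCC
F8 | step 15 | (E)-4-iodo-2-methylbut-3-en-2-ol | CC(C)(O)/C=C/I
F9 | step 15 | methyl 3-[(4E)-3,6-dihydroxy-6-methylhepta-1,4-dien-2-yl]-1-hydroxy-6-methyl-7-oxobicyclo[4.3.1]decane-2-carboxylate (carbinol epimers) | COC(=O)[C@H]1[C@H](C(=C)C(O)/C=C/C(C)(C)O)CC[C@]2(C)C[C@@]1(O)CCC2=O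
F10 | step 15 | methyl 3-[(2E,4E)-1,6-dihydroxy-6-methylhepta-2,4-dien-2-yl]-1-hydroxy-6-methyl-7-oxobicyclo[4.3.1]decane-2-carboxylate | COC(=O)[C@H]1[C@H](/C(=C\C=C\C(C)(C)O)CO)CC[C@]2(C)C[C@@]1(O)CCC2=O
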